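(Readings and results come from a simulation with made-up constants.)

No rate constant is to hand for this flask, so the reply to your hunch rests on the grey run, which is this same flask followed so far.

- grey: solid substrate 0.21 M; reagent 1.2 equiv; the very flask that is asked about, followed so far
- flask: solid substrate 0.21 M; reagent 1.20 equiv; time 2.5 h

grey run (percent of the solid substrate charged)

| time / min | solid substrate / % | bis adduct / % | single product / % |
|---|---|---|---|
| 12.0 | 0.4 | 16.9 | 66.5 |
| 25.0 | 0.7 | 23.6 | 68.5 |
| 30.0 | 0.6 | 24.9 | 68.9 |
| 50.0 | 0.5 | 25.3 | 68.2 |

(scatter of a reading: 0.5 percentage points)

- the analysis behind the earlier runs scatters by 0.5 percentage points, standard deviation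
- at the start none of the solid substrate is in solution
- what has only dissolved of solid substrate counts as not reacted
- what has gone from starting material into another species counts as reacted, even if it can come back
- starting material means what is dissolved; the solid is not counted in it
- a reading or a percentage of bis adduct counts all its forms, free or not

1. part of the solid substrate that has turned into other species by 2.5 h (what has only dissolved does not count)
2. how much bis adduct there is at 2.5 h, in percent of the solid substrate charged
3. how much single product there is at 2.5 h, in percent of the solid substrate charged
4. how much starting material there is at 2.5 h, in percent of the solid substrate charged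
5. amount of bis adduct if the flask were left three thousand times as long, in percent of the solid substrate charged

Follow one molecule. Starting material takes one reagent and reaches a fork: it stays single product or takes a second reagent and becomes bis adduct. At 50.0 min, [single product] + 2×[bis adduct] reads 119% against a charge of 1.20 equiv, so the reagent, here the limiting reagent, looks spent, and my reckoning takes it as wholly used. Over the readings at 30.0 min and 50.0 min, the chance of the second branch is the fork share:

f = [bis adduct]/([bis adduct] + [single product]) = 0.268

Each molecule served costs 1 + f reagent, so:

served = 1.20 equiv/(1 + f) = 0.946

bis adduct = served × f = 0.254

single product = served × (1 − f) = 0.692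

The forecast, on the ground that “nothing moves beyond scatter”, gives at 2.5 h conversion 93.7%, bis adduct 25.2%, single product 68.5% and starting material 0.55%. For the long wait it leans separately towards slow redistribution of bis adduct with starting material into single product, and gives 21.5% of bis adduct. My count speaks neither to the starting material nor to the long wait.

The flask gives conversion 97.8%, bis adduct 26.0%, single product 67.9%, starting material 2.25%, and 26.0% after the long wait, so the forecast held within its margins.

    crystals ⇌ bis adduct, rate k1*(cs1 - [bis adduct]) while solid is left; crystals form when [bis adduct] > cs1 (solubility = 5.40 mM, k = 1.04 s⁻¹)
    reagent + single product → bis adduct (k = 0.00582 M⁻¹ s⁻¹)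
    starting material ⇌ dormant form (K = 1.68, k = 0.00678 s⁻¹)
    starting material + reagent → single product (k = 0.145 M⁻¹ s⁻¹)
    solid substrate ⇌ starting material, rate k5*(cs5 - [starting material]) while solid is left; crystals form when [starting material] > cs5 (solubility = 29.0 mM, k = 0.0209 s⁻¹)

At 2.5 h this flask has f = 0.277, and its count [single product] + 2×[bis adduct] stands at 120%, while the dormant form, 3.78%, carries no reagent. The neighbour flask, with 0.084 M of solid substrate at the same equivalents, would by the grey f hold 0.254 of bis adduct and 0.692 of single product. It holds 23.7% and 72.4%, so its fork share of 0.247 is smaller than the grey one, and 0.17% of its reagent is left.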